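**Plan**
- Retrosynthesis: the three MOM ethers and the C2–H bond are removed first, leading back to a flavone. Ring C of the flavone is then cut at C4a–C4, C4–C3 and O1–C2. Last, the bond from C6 to the first carbon of the side chain is cut to an aryllithium and an aldehyde.
- Enabling feature: C4 is a single carbonyl carbon between C4a of ring A and C3, and O1 is a phenol oxygen on C8a. Ring C is therefore an ortho-iodophenol (C4a–I, C8a–OH) plus CO (C4) plus an arylalkyne (C3, C2 and ring B).
- Forward order: rings A and B are bought. Ring A receives the C10 chain and the iodine (steps 1–6) and ring B its ethynyl group (steps 7–8). Ring C closes in step 9, then C2=C3 is reduced and the phenols are freed.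
- Stereochemistry: the side-chain (3S) centre is that of (S)-citronellal and is never touched. The E-alkene comes from a dehydration toward the aryl ring. (2S) is set on the flat flavone by a chiral copper hydride catalyst.

Key step: step 9

Assumption: (S)-citronellal of high enantiomeric purity is used, and the ligand antipode written in step 10 is the one assumed to give (2S); this is to be confirmed on a model flavone and the mirror-image ligand used if hydride arrives at the other face.

**Route**

Step 1
Reactants: 1 phloroglucinol (benzene-1,3,5-triol)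
Product: 2 3,5-bis(methoxymethoxy)phenol
Conditions: MOMCl (2.0 equiv), i-Pr2NEt, DMF, 0 °C to rt
Reagents that add atoms: chloromethyl methyl ether (MOMCl), COCCl
Why: Williamson-type O-alkylation of the phenoxides by the chloromethyl ether; the reaction is statistical on the threefold-symmetric triol, so the bis-ether is to be separated from mono- and tris-ether by chromatography and the mono-ether resubmitted.

Step 2
Reactants: 2 3,5-bis(methoxymethoxy)phenol
Product: 3 [3,5-bis(methoxymethoxy)phenoxy]tri(propan-2-yl)silane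
Conditions: TIPSCl, imidazole, DMF, rt
Reagents that add atoms: chlorotri(propan-2-yl)silane (TIPSCl), CC(C)[Si](Cl)(C(C)C)C(C)C
Why: Imidazole-promoted silylation of the phenol masks the oxygen that will become O1 with a bulky group that withstands n-BuLi, directs no metalation and can later be removed by fluoride without touching the MOM ethers.

Step 3
Reactants: 3 [3,5-bis(methoxymethoxy)phenoxy]tri(propan-2-yl)silane; 4 (S)-citronellal [(3S)-3,7-dimethyloct-6-enal]
Product: 6 (3S)-1-{2,6-bis(methoxymethoxy)-4-[tri(propan-2-yl)silyloxy]phenyl}-3,7-dimethyloct-6-en-1-ol (both C1 epimers), via aryllithium 5 (not isolated)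
Conditions: n-BuLi, THF, 0 °C; then 4, −78 to 0 °C; H2O
Reagents that add atoms: none
Why: Directed ortho-metalation takes place at the ring position flanked by the two chelating OMOM groups and the aryllithium adds 1,2 to the aldehyde; the new carbinol centre forms without control, which is harmless because step 4 removes it, and the (3S) centre is β to the carbonyl and cannot enolise.

Step 4
Reactants: 6 (3S)-1-{2,6-bis(methoxymethoxy)-4-[tri(propan-2-yl)silyloxy]phenyl}-3,7-dimethyloct-6-en-1-ol
Product: 7 {4-[(1E,3S)-3,7-dimethylocta-1,6-dien-1-yl]-3,5-bis(methoxymethoxy)phenoxy}tri(propan-2-yl)silane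
Conditions: Burgess reagent, THF, 50 °C
Reagents that add atoms: none
Why: Burgess dehydration by syn-elimination of the sulfamate ester under neutral conditions can only take a hydrogen from C2 of the chain and should give the conjugated E-styrene, in which the aryl group and the branched chain avoid each other; the free benzylic cation that acid would form, and the remote alkene would trap, is avoided.

Step 5
Reactants: 7 {4-[(1E,3S)-3,7-dimethylocta-1,6-dien-1-yl]-3,5-bis(methoxymethoxy)phenoxy}tri(propan-2-yl)silane
Product: 8 4-[(1E,3S)-3,7-dimethylocta-1,6-dien-1-yl]-3,5-bis(methoxymethoxy)phenol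
Conditions: TBAF, AcOH, THF, 0 °C
Reagents that add atoms: none
Why: Fluoride-driven cleavage of the aryl silyl ether leaves MOM ethers and alkenes alone, and the acetic acid buffer keeps the electron-rich phenol from standing as its air-sensitive phenoxide.

Step 6
Reactants: 8 4-[(1E,3S)-3,7-dimethylocta-1,6-dien-1-yl]-3,5-bis(methoxymethoxy)phenol
Product: 9 4-[(1E,3S)-3,7-dimethylocta-1,6-dien-1-yl]-2-iodo-3,5-bis(methoxymethoxy)phenol
Conditions: NIS (1.0 equiv), CH2Cl2, −40 to 0 °C, dark
Reagents that add atoms: N-iodosuccinimide (NIS), O=C1CCC(=O)N1I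
Why: Electrophilic aromatic iodination ortho to the free hydroxyl of a phloroglucinol-type ring should be much faster than attack on either alkene; the two open ring positions are equivalent by symmetry, so one equivalent of NIS can give only one mono-iodide.

Step 7
Reactants: 10 4-hydroxybenzaldehyde
Product: 11 4-(methoxymethoxy)benzaldehyde
Conditions: MOMCl, i-Pr2NEt, CH2Cl2, 0 °C to rt
Reagents that add atoms: chloromethyl methyl ether (MOMCl), COCCl
Why: Standard MOM protection of a phenol by O-alkylation, so that ring B carries the same protecting group as ring A.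

Step 8
Reactants: 11 4-(methoxymethoxy)benzaldehyde
Product: 12 1-ethynyl-4-(methoxymethoxy)benzene
Conditions: dimethyl (1-diazo-2-oxopropyl)phosphonate, K2CO3, MeOH, rt
Reagents that add atoms: dimethyl (1-diazo-2-oxopropyl)phosphonate (Ohira–Bestmann reagent), COP(=O)(OC)C(=[N+]=[N-])C(C)=O
Why: Seyferth–Gilbert homologation in the Ohira–Bestmann variant turns the aldehyde into the terminal alkyne with one added carbon under mild carbonate conditions that the MOM ether tolerates.

Step 9
Reactants: 9 4-[(1E,3S)-3,7-dimethylocta-1,6-dien-1-yl]-2-iodo-3,5-bis(methoxymethoxy)phenol; 12 1-ethynyl-4-(methoxymethoxy)benzene; 13 carbon monoxide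
Product: 16 6-[(1E,3S)-3,7-dimethylocta-1,6-dien-1-yl]-5,7-bis(methoxymethoxy)-2-[4-(methoxymethoxy)phenyl]-4H-chromen-4-one, via ortho-hydroxyaryl ynone 14 (not isolated), via diethylamino enone 15 (not isolated)
Conditions: PdCl2(PPh3)2 (5 mol %), CO (20 bar), Et2NH, 110 °C, autoclave
Reagents that add atoms: none
Why: Zerovalent palladium, formed in situ from PdCl2(PPh3)2, inserts into the C–I bond of 9, CO insertion gives an aroyl–palladium species, and copper-free coupling with the amine-deprotonated alkyne 12 releases ynone 14, which creates C4a–C4 and C4–C3. Diethylamine then adds to the ynone to give enaminone 15, and the neighbouring phenol displaces the amine at C2, which creates O1–C2. The closest known reaction type is the palladium-catalysed carbonylative Sonogashira coupling–cyclisation of 2-iodophenols with terminal arylalkynes to flavones. Ring C closes in a 6-endo mode (6-endo-trig addition–elimination on the enaminone, formally 6-endo-dig on the ynone), and the amine detour is what keeps the phenoxide from the 5-exo-dig path to the aurone. No stereocentre is formed, and the (3S) centre of the side chain lies far from every reacting site. The step needs carbonylative rather than direct alkynylation (secured by CO pressure and the absence of copper) and 6- rather than 8-substitution (secured by the substrate: the only free hydroxyl flanks the iodine, the other two oxygens are MOM ethers, and the iodine could only enter one of two equivalent positions of phenol 8).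

Step 10
Reactants: 16 6-[(1E,3S)-3,7-dimethylocta-1,6-dien-1-yl]-5,7-bis(methoxymethoxy)-2-[4-(methoxymethoxy)phenyl]-4H-chromen-4-one
Product: 18 (2S)-6-[(1E,3S)-3,7-dimethylocta-1,6-dien-1-yl]-5,7-bis(methoxymethoxy)-2-[4-(methoxymethoxy)phenyl]-2,3-dihydro-4H-chromen-4-one, via silyl enol ether 17 (not isolated)
Conditions: Cu(OAc)2 (5 mol %), (S)-DTBM-SEGPHOS (5.5 mol %), (EtO)2MeSiH, toluene, 0 °C to rt; then AcOH, THF–H2O, 0 °C
Reagents that add atoms: none
Why: Copper hydride-catalysed asymmetric conjugate reduction of the chromone C2=C3 bond, in which the bisphosphine-bound CuH delivers hydride to one face of C2 and so sets (2S) under ligand control; the enolate is silylated to 17, which shields C2 from ring-opening epimerisation and C4 from 1,2-reduction until the mild hydrolytic work-up, and the unactivated alkenes are not reduced.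

Step 11
Reactants: 18 (2S)-6-[(1E,3S)-3,7-dimethylocta-1,6-dien-1-yl]-5,7-bis(methoxymethoxy)-2-[4-(methoxymethoxy)phenyl]-2,3-dihydro-4H-chromen-4-one
Product: 19 (2S)-6-[(1E,3S)-3,7-dimethylocta-1,6-dien-1-yl]-5,7-dihydroxy-2-(4-hydroxyphenyl)-2,3-dihydro-4H-chromen-4-one
Conditions: 3 M aq. HCl, MeOH, 40 °C
Reagents that add atoms: none
Why: Acid-catalysed acetal exchange with methanol frees the three phenols; the C2 centre should hold in dilute acid because flavanone ring opening is a base-driven retro-oxa-Michael process, and the low temperature is chosen to spare the styrene and the trisubstituted alkene.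

**Compound list**
1 | phloroglucinol (benzene-1,3,5-triol) | Oc1cc(O)cc(O)c1 | starting material
2 | 3,5-bis(methoxymethoxy)phenol | COCOc1cc(O)cc(OCOC)c1 | intermediate
3 | [3,5-bis(methoxymethoxy)phenoxy]tri(propan-2-yl)silane | COCOc1cc(OCOC)cc(O[Si](C(C)C)(C(C)C)C(C)C)c1 | intermediate
4 | (S)-citronellal, (3S)-3,7-dimethyloct-6-enal | CC(C)=CCC[C@H](C)CC=O | starting material
5 | {2,6-bis(methoxymethoxy)-4-[tri(propan-2-yl)silyloxy]phenyl}lithium | [Li]c1c(OCOC)cc(O[Si](C(C)C)(C(C)C)C(C)C)cc1OCOC | intermediate
6 | (3S)-1-{2,6-bis(methoxymethoxy)-4-[tri(propan-2-yl)silyloxy]phenyl}-3,7-dimethyloct-6-en-1-ol (both C1 epimers) | CC(C)=CCC[C@H](C)CC(O)c1c(OCOC)cc(O[Si](C(C)C)(C(C)C)C(C)C)cc1OCOC | intermediate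
7 | {4-[(1E,3S)-3,7-dimethylocta-1,6-dien-1-yl]-3,5-bis(methoxymethoxy)phenoxy}tri(propan-2-yl)silane | CC(C)=CCC[C@H](C)/C=C/c1c(OCOC)cc(O[Si](C(C)C)(C(C)C)C(C)C)cc1OCOC | intermediate
8 | 4-[(1E,3S)-3,7-dimethylocta-1,6-dien-1-yl]-3,5-bis(methoxymethoxy)phenol | CC(C)=CCC[C@H](C)/C=C/c1c(OCOC)cc(O)cc1OCOC | intermediate
9 | 4-[(1E,3S)-3,7-dimethylocta-1,6-dien-1-yl]-2-iodo-3,5-bis(methoxymethoxy)phenol | CC(C)=CCC[C@H](C)/C=C/c1c(OCOC)cc(O)c(I)c1OCOC | intermediate
10 | 4-hydroxybenzaldehyde | O=Cc1ccc(O)cc1 | starting material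
11 | 4-(methoxymethoxy)benzaldehyde | COCOc1ccc(C=O)cc1 | intermediate
12 | 1-ethynyl-4-(methoxymethoxy)benzene | C#Cc1ccc(OCOC)cc1 | intermediate
13 | carbon monoxide | [C-]#[O+] | starting material
14 | 1-{3-[(1E,3S)-3,7-dimethylocta-1,6-dien-1-yl]-6-hydroxy-2,4-bis(methoxymethoxy)phenyl}-3-[4-(methoxymethoxy)phenyl]prop-2-yn-1-one | CC(C)=CCC[C@H](C)/C=C/c1c(OCOC)cc(O)c(C(=O)C#Cc2ccc(OCOC)cc2)c1OCOC | intermediate
15 | 3-(diethylamino)-1-{3-[(1E,3S)-3,7-dimethylocta-1,6-dien-1-yl]-6-hydroxy-2,4-bis(methoxymethoxy)phenyl}-3-[4-(methoxymethoxy)phenyl]prop-2-en-1-one (push–pull C=C, geometry not fixed) | CCN(CC)C(=CC(=O)c1c(O)cc(OCOC)c(/C=C/[C@@H](C)CCC=C(C)C)c1OCOC)c1ccc(OCOC)cc1 | intermediate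
16 | 6-[(1E,3S)-3,7-dimethylocta-1,6-dien-1-yl]-5,7-bis(methoxymethoxy)-2-[4-(methoxymethoxy)phenyl]-4H-chromen-4-one | CC(C)=CCC[C@H](C)/C=C/c1c(OCOC)cc2oc(-c3ccc(OCOC)cc3)cc(=O)c2c1OCOC | intermediate
17 | (2S)-4-{[diethoxy(methyl)silyl]oxy}-6-[(1E,3S)-3,7-dimethylocta-1,6-dien-1-yl]-5,7-bis(methoxymethoxy)-2-[4-(methoxymethoxy)phenyl]-2H-chromene | CC(C)=CCC[C@H](C)/C=C/c1c(OCOC)cc2c(c1OCOC)C(O[Si](C)(OCC)OCC)=C[C@@H](c1ccc(OCOC)cc1)O2 | intermediate
18 | (2S)-6-[(1E,3S)-3,7-dimethylocta-1,6-dien-1-yl]-5,7-bis(methoxymethoxy)-2-[4-(methoxymethoxy)phenyl]-2,3-dihydro-4H-chromen-4-one | CC(C)=CCC[C@H](C)/C=C/c1c(OCOC)cc2c(c1OCOC)C(=O)C[C@@H](c1ccc(OCOC)cc1)O2 | intermediate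
19 | (2S)-6-[(1E,3S)-3,7-dimethylocta-1,6-dien-1-yl]-5,7-dihydroxy-2-(4-hydroxyphenyl)-2,3-dihydro-4H-chromen-4-one | CC(C)=CCC[C@H](C)/C=C/c1c(O)cc2c(c1O)C(=O)C[C@@H](c1ccc(O)cc1)O2 | target

**Count and risks**

Total steps: 11. Longest linear sequence: 9 steps (steps 1–6, then 9, 10 and 11); the alkyne branch is steps 7–8.

Step 9. What may go wrong:
- slow oxidative addition at the electron-rich, doubly ortho-substituted C–I bond;
- direct alkynylation without CO uptake, followed by 5-endo closure to a benzofuran;
- capture of the aroyl–palladium species by diethylamine (aminocarbonylation);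
- 5-exo closure to the aurone.

The fallback sets out from 9 and 12 and returns at ynone 14, now isolated, and then at flavone 16. Alkyne 12 is deprotonated (n-BuLi, THF, −78 °C) and acylated with N-methoxy-N-methylcarbamoyl chloride to give N-methoxy-3-[4-(methoxymethoxy)phenyl]-N-methylprop-2-ynamide F1. Iodophenol 9 is deprotonated with MeMgCl and submitted to iodine–magnesium exchange with i-PrMgCl·LiCl (THF, −20 °C) to give chloromagnesium 2-(chloromagnesio)-4-[(1E,3S)-3,7-dimethylocta-1,6-dien-1-yl]-3,5-bis(methoxymethoxy)phenolate F2. Acylation of F2 by F1 should give 14 after aqueous work-up, and warming 14 with Et2NH in EtOH closes ring C through 15 to 16. C4 then comes from the amide carbonyl instead of CO and no palladium is involved.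

Step 10. What may go wrong:
- low conversion of the electron-rich 2-aryl-5-alkoxychromone, which lies at the unreactive end of the chromones this reduction has been applied to;
- poor facial selectivity at C2;
- β-elimination of the enolate that opens ring C and leads to over-reduction;
- 1,2-reduction at C4.

The fallback sets out from 16 and returns at 18. Conjugate reduction with LiBH(s-Bu)3 (THF, −78 °C) should give (2RS)-6-[(1E,3S)-3,7-dimethylocta-1,6-dien-1-yl]-5,7-bis(methoxymethoxy)-2-[4-(methoxymethoxy)phenyl]-2,3-dihydro-4H-chromen-4-one F3 as both C2 epimers. Kinetic resolution by asymmetric transfer hydrogenation (RhCl(Cp*)[(R,R)-TsDPEN], HCO2H–Et3N, EtOAc, rt) should then reduce only the (2R) epimer, to (2R,4R)-6-[(1E,3S)-3,7-dimethylocta-1,6-dien-1-yl]-5,7-bis(methoxymethoxy)-2-[4-(methoxymethoxy)phenyl]-3,4-dihydro-2H-chromen-4-ol F4. Ketone 18 is left behind and separated by chromatography. At most half of the material can be recovered this way.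

Step 11. What may go wrong:
- protonation of the styrene or of the trisubstituted alkene, followed by capture by a flanking phenol or by the remote alkene (cyclisation of the side chain);
- addition of methanol or water to the alkenes;
- partial epimerisation at C2 by reversible opening of ring C.

The fallback sets out from 18 and returns at 19. TMSOTf with 2,2′-bipyridyl (CH2Cl2, 0 °C) exchanges the aryl MOM ethers for silyl ethers without free Brønsted acid and should give (2S)-6-[(1E,3S)-3,7-dimethylocta-1,6-dien-1-yl]-5,7-bis(trimethylsilyloxy)-2-[4-(trimethylsilyloxy)phenyl]-2,3-dihydro-4H-chromen-4-one F5. Water added to the same flask hydrolyses the silyl ethers near neutral pH to 19.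

**Further compounds**
F1 | step 9 | N-methoxy-3-[4-(methoxymethoxy)phenyl]-N-methylprop-2-ynamide | CON(C)C(=O)C#Cc1ccc(OCOC)cc1
F2 | step 9 | chloromagnesium 2-(chloromagnesio)-4-[(1E,3S)-3,7-dimethylocta-1,6-dien-1-yl]-3,5-bis(methoxymethoxy)phenolate | Cl[Mg]Oc1cc(OCOC)c(/C=C/[C@@H](C)CCC=C(C)C)c(OCOC)c1[Mg]Cl
F3 | step 10 | (2RS)-6-[(1E,3S)-3,7-dimethylocta-1,6-dien-1-yl]-5,7-bis(methoxymethoxy)-2-[4-(methoxymethoxy)phenyl]-2,3-dihydro-4H-chromen-4-one (both C2 epimers) | CC(C)=CCC[C@H](C)/C=C/c1c(OCOC)cc2c(c1OCOC)C(=O)CC(c1ccc(OCOC)cc1)O2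
F4 | step 10 | (2R,4R)-6-[(1E,3S)-3,7-dimethylocta-1,6-dien-1-yl]-5,7-bis(methoxymethoxy)-2-[4-(methoxymethoxy)phenyl]-3,4-dihydro-2H-chromen-4-ol | CC(C)=CCC[C@H](C)/C=C/c1c(OCOC)cc2c(c1OCOC)[C@H](O)C[C@H](c1ccc(OCOC)cc1)O2
F5 | step 11 | (2S)-6-[(1E,3S)-3,7-dimethylocta-1,6-dien-1-yl]-5,7-bis(trimethylsilyloxy)-2-[4-(trimethylsilyloxy)phenyl]-2,3-dihydro-4H-chromen-4-one | CC(C)=CCC[C@H](C)/C=C/c1c(O[Si](C)(C)C)cc2c(c1O[Si](C)(C)C)C(=O)C[C@@H](c1ccc(O[Si](C)(C)C)cc1)O2
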